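Late on, the runs have little to show: by 40.0 h each holds hardly any target, so the peak lies in the early hours.

all flasks: starting material 0.087 M

| charge | second substrate | free enzyme | remark | time |
|---|---|---|---|---|
| Wednesday's | 0.348 M | 7 µM | run made earlier |  |
| Sunday's | 0.348 M | 28 µM | run made earlier |  |
| Thursday's | 0.52 M | 14 µM | run made earlier |  |
| flask | 0.348 M | 14 µM |  | 30 h |

| run | time / h | target / % | starting material / % |
|---|---|---|---|
| Wednesday's | 0.333 | 15.3 | 80.9 |
| Wednesday's | 1.50 | 31.7 | 32.2 |
| Wednesday's | 8.00 | 2.7 | 0.4 |
| Wednesday's | 40.0 | 1.7 | 1.1 |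
| Sunday's | 0.333 | 45.4 | 38.8 |
| Sunday's | 1.50 | 11.4 | 0.1 |
| Sunday's | 8.00 | 3.9 | 2.5 |
| Sunday's | 40.0 | 3.5 | 0 |
| Thursday's | 0.333 | 31.1 | 63.6 |
| Thursday's | 1.50 | 23.6 | 7.2 |
| Thursday's | 8.00 | 3.5 | 0.6 |
| Thursday's | 40.0 | 1.5 | 0.7 |

(readings scatter by 1 percentage point)

- the moment within 30 h at which there is most target
- the amount of target, in percent of the starting material charged, at that time
- the first time at which target reaches 20%, in the same percent



I rank the rates, fastest first. Sunday's first reading gives a first-order use of starting material of 2.84 h⁻¹. With 4.00 times Wednesday's free enzyme, the logarithmic loss at that time is 4.47 times Wednesday's, so I scale by enzyme: 1.42 h⁻¹ for this flask, half gone in 0.488 h.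

The next rung I reckon against starting material, not the clock. The loss ratio (a selectivity factor) is target's first-order loss rate over starting material's. Time drops out of it, and near a ratio of one the peak height is the inverse of e times its square root. Taking the highest readings as peaks, with their scatter, gives 1.35 on Wednesday and 0.657 on Sunday, lower with more enzyme. I assume the ratio runs straight in reciprocal enzyme, which gives this flask 0.887, its loss ratio. Target's loss, 1.26 h⁻¹, is then slightly slower than the use of starting material, and I expect a peak of 39.1% at 0.747 h.

The bottom rung is the tail: Wednesday's target readings sink at about 0.0145 h⁻¹, far slower than my early loss of target, though that figure rests on a drop of 1 percentage point against a scatter of 1 point.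

The forecast says 39% at 0.75 h, and 20% at 0.19 h, holding that “Target is consumed too, but less than proportionally to enzyme”.

The flask gives 39.1% at 0.685 h, and reaches 20% at 0.190 h; my loss ratio of 0.887 stood for 39.1% at 0.747 h, a peak time later than the flask's.

    starting material + free enzyme ⇌ first complex (K = 8.90 M⁻¹, k = 89000 M⁻¹ min⁻¹)
    first complex → loaded enzyme + first product (k = 340 min⁻¹)
    second substrate + loaded enzyme ⇌ second complex (K = 3.70 M⁻¹, k = 30000 M⁻¹ min⁻¹)
    second complex → free enzyme + target (k = 1600 min⁻¹)
    target + first product → side product (k = 0.520 M⁻¹ min⁻¹)
    target + free enzyme ⇌ isomer of the product + free enzyme, rate k6*[free enzyme]*[target] forward; the back reaction follows from the equilibrium constant (K = 2.40, k = 720 M⁻¹ min⁻¹)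

For the neighbour with 8.4 × 10⁻⁶ M of free enzyme, the same line gives 1.19 and so 33.7%, and that flask gives 33.6%. At 0.499 h the asked flask uses target 2.8 times faster with first product than by the forward step to the isomer of the product alone. At 30.0 h it holds 95.1% side product against 1.28% target.

All runs are simulated with constants of no real substance; noise was put on by code.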